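If you follow the substrate left in a run once the run is under way, you can read how the rate depends on the charge of catalyst, and Wednesday's flask needs exactly that dependence.

| setting | Monday's | Friday's | Saturday's | Sunday's | Wednesday's |
|---|---|---|---|---|---|
| substrate | 0.400 M | 0.200 M | 0.200 M | 0.400 M | 0.130 M |
| catalyst | 0.0320 M | 0.0320 M | 0.0320 M | 0.0960 M | 0.0110 M |
| time |  |  |  |  | 47 h |

| run | time / h | [product] / M |
|---|---|---|
| Monday's run | 1.9 | 0.009 |
| Monday's run | 3.2 | 0.017 |
| Monday's run | 5.5 | 0.035 |
| Monday's run | 9.4 | 0.071 |
| Monday's run | 16 | 0.126 |
| Monday's run | 27 | 0.203 |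
| Monday's run | 47 | 0.301 |
| Friday's run | 1.9 | 0.006 |
| Friday's run | 3.2 | 0.013 |
| Friday's run | 5.5 | 0.026 |
| Friday's run | 9.4 | 0.045 |
| Friday's run | 16 | 0.079 |
| Friday's run | 27 | 0.121 |
| Friday's run | 47 | 0.160 |
| Saturday's run | 1.9 | 0.006 |
| Saturday's run | 3.2 | 0.010 |
| Saturday's run | 5.5 | 0.019 |
| Saturday's run | 9.4 | 0.046 |
| Saturday's run | 16 | 0.081 |
| Saturday's run | 27 | 0.119 |
| Saturday's run | 47 | 0.163 |
| Sunday's run | 1.9 | 0.051 |
| Sunday's run | 3.2 | 0.125 |
| Sunday's run | 5.5 | 0.254 |
| Sunday's run | 9.4 | 0.359 |
| Sunday's run | 16 | 0.399 |
| Sunday's run | 27 | 0.402 |
| Sunday's run | 47 | 0.396 |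

(readings scatter by 0.003 M)

- Overall: substrate -> product, with catalyst as catalyst.
- Constant volume, constant temperature.
- Readings of a species count what is bound in complexes too.
- An order is taken over about fifteen percent of the charge, up and down.

1. order of the initial rate in [catalyst], near the charge of the Monday's run, the rate being that where two percent of its substrate are product
2. order of the initial rate in [substrate], near the charge of the Monday's run, the rate being that where two percent of its substrate are product (one fixed amount of product, the same in the runs compared)
3. the Friday's run starts with 0.200 M less of substrate than the Monday's run, and with no product. Compared where both hold the same amount of substrate, once fifteen percent of what the Friday's run was charged with has turned into product, is the Friday's run faster, slower or alike (within a tenth)?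
4. product in the Wednesday's run at 47 h, as a share of the substrate charged
5. which of these the readings show (the catalyst dies by itself / nothing beyond the main steps / the catalyst wakes slowly / the catalyst dies in pairs / the product binds the substrate)

Monday's run speeds up at first, from 0.00474 M h⁻¹ over the opening stretch to 0.00923 M h⁻¹ between 5.5 h and 9.4 h, although its substrate is falling, so I read the catalyst dependence later. Monday's substrate falls with a first-order constant of 0.0328 h⁻¹ from 16 h to 47 h. Sunday's falls from nearly the same concentration with 0.275 h⁻¹ from 3.2 h to 5.5 h, on 3.00 times the catalyst. Between these two stretches that makes the order in [catalyst], as read, 1.94, so I take it as second order.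

The quantity to carry is therefore the first-order constant of substrate loss divided by the square of the catalyst charge, the catalyst-squared constant. Friday's and Saturday's runs, from 16 h to 47 h, give on average 35.8 M⁻² h⁻¹, starting near 0.121 M of substrate, close to Wednesday's charge of 0.130 M. Wednesday's 0.0110 M of catalyst then gives 0.00433 h⁻¹, and over 47 h my reckoning gives 18.4%, with the early delay ignored.

In the order asked, the forecast said 1.5, 0.45, alike, 23% and the catalyst wakes slowly, on the ground “That is an induction, so the catalyst wakes slowly”, and its share for Wednesday's run stands higher than mine.

In the same order, the flask gives 1.4, 0.33, alike, 18.0% and the catalyst wakes slowly.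

    active catalyst + substrate ⇌ catalyst-substrate complex, settled at all times (0.9580 M⁻¹)
    catalyst-substrate complex + active catalyst → product + 2 active catalyst (47.16 M⁻¹ h⁻¹)
    catalyst → active catalyst (0.9108 h⁻¹)

Near Monday's charge the early order in [catalyst] is 1.4, against 2.0 with all catalyst active from the start, a gap that comes from the slowness of the step from catalyst to active catalyst. Carried to Sunday's run, which differs from Friday's and Saturday's runs in both charges, 35.8 M⁻² h⁻¹ gives a half-time of 2.10 h, but Sunday's own half-time stood at 4.43 h.

The numbers in the tables were generated by integration for substances that don't exist.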